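**Retrosynthetic overview**
- The benzylic carbinol is made last, by ketoreductase reduction of the free-phenol aryl ketone (7-oxo lactone), so the acid-labile p-hydroxybenzylic alcohol never needs protection.
- The γ-butyrolactone, the only ring formed, comes from hydroxymethylation of an α-benzyl-γ-keto acid with formaldehyde followed by lactonisation. The ketone-α centre settles trans to the benzyl group.
- The aryl ketone comes from the Weinreb amide of a benzylsuccinate half-ester and an aryl Grignard reagent.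
- The benzyl-bearing stereocentre is set first, by asymmetric hydrogenation of a Stobbe half-ester with [Rh(cod)((S,S)-Et-DuPHOS)]BF4. The half-ester comes from O-benzylvanillin and dimethyl succinate.

Assumption: 1 and 7 are bought as catalogue compounds (each is otherwise one O-benzylation from vanillin or 4-bromo-2-methoxyphenol), and the ketoreductase is picked from a commercial screening panel.

**Step 1**
Reactants: 1 4-(benzyloxy)-3-methoxybenzaldehyde; 2 dimethyl succinate
Product: 3 (E)-4-[4-(benzyloxy)-3-methoxyphenyl]-3-(methoxycarbonyl)but-3-enoic acid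
Conditions: NaOMe (2.2 equiv), MeOH, reflux; then 2 M HCl, 0 °C; recrystallise
Reagents that add atoms: none
Why: Stobbe condensation, in which the succinate enolate adds to the non-enolisable aldehyde and the paraconate intermediate opens by E1cB to give the (E)-alkylidene half-ester with the ester on the alkene carbon.

**Step 2**
Reactants: 3 (E)-4-[4-(benzyloxy)-3-methoxyphenyl]-3-(methoxycarbonyl)but-3-enoic acid
Product: 4 (R)-4-[4-(benzyloxy)-3-methoxyphenyl]-3-(methoxycarbonyl)butanoic acid
Conditions: [Rh(cod)((S,S)-Et-DuPHOS)]BF4 (0.5 mol %), H2 (5 bar), NaOMe (10 mol %), degassed MeOH, 25 °C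
Reagents that add atoms: none
Why: Asymmetric hydrogenation of an itaconate-type half-ester, in which the carboxylate–alkene chelate on the C2-symmetric bisphospholane complex fixes the face of H2 delivery and sets the first stereocentre as R (sense assigned by analogy with enamide reductions and confirmed by chiral HPLC on the first batch, the antipodal ligand giving S), while aryl benzyl ethers are inert to this homogeneous catalyst.

**Step 3**
Reactants: 4 (R)-4-[4-(benzyloxy)-3-methoxyphenyl]-3-(methoxycarbonyl)butanoic acid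
Product: 6 methyl (R)-2-[4-(benzyloxy)-3-methoxybenzyl]-4-[methoxy(methyl)amino]-4-oxobutanoate, via acyl imidazolide 5 (not isolated)
Conditions: CDI (1.15 equiv), CH2Cl2, 20 °C, 1 h; then MeNHOMe·HCl (1.3 equiv), 20 °C
Reagents that add atoms: 1,1'-carbonyldiimidazole, O=C(n1ccnc1)n1ccnc1 (its imidazole is carried only in 5); N,O-dimethylhydroxylamine hydrochloride, CNOC.Cl
Why: Carboxyl activation as the acyl imidazolide followed by aminolysis gives the Weinreb amide under neutral conditions that touch neither the methyl ester nor the stereocentre.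

**Step 4**
Reactants: 6 methyl (R)-2-[4-(benzyloxy)-3-methoxybenzyl]-4-[methoxy(methyl)amino]-4-oxobutanoate; 7 1-(benzyloxy)-4-bromo-2-methoxybenzene
Product: 9 methyl (R)-2-[4-(benzyloxy)-3-methoxybenzyl]-4-[4-(benzyloxy)-3-methoxyphenyl]-4-oxobutanoate, via arylmagnesium bromide 8 (not isolated)
Conditions: 7, Mg turnings, I2 (cat.), THF, 45 °C; then add to 6 (1.3 equiv of 8), THF, −20 → 0 °C; 1 M HCl quench, 0 °C
Reagents that add atoms: magnesium, [Mg] (carried only in 8)
Why: Weinreb ketone synthesis, in which the chelated tetrahedral adduct stops over-addition and the α-branched methyl ester reacts much more slowly than the amide at −20 °C.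

**Step 5**
Reactants: 9 methyl (R)-2-[4-(benzyloxy)-3-methoxybenzyl]-4-[4-(benzyloxy)-3-methoxyphenyl]-4-oxobutanoate
Product: 10 (R)-2-[4-(benzyloxy)-3-methoxybenzyl]-4-[4-(benzyloxy)-3-methoxyphenyl]-4-oxobutanoic acid
Conditions: LiOH (2 equiv), THF/H2O 3:1, 0 → 20 °C; then 1 M HCl; recrystallise
Reagents that add atoms: lithium hydroxide, [Li+].[OH-] (its oxygen becomes the acid OH)
Why: Ester saponification by acyl–oxygen cleavage at low temperature, where the carboxylate formed shields the α-stereocentre from enolisation and crystallisation of the acid can raise the ee.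

**Step 6**
Reactants: 10 (R)-2-[4-(benzyloxy)-3-methoxybenzyl]-4-[4-(benzyloxy)-3-methoxyphenyl]-4-oxobutanoic acid; 11 formaldehyde
Product: 13 (3R,4R)-3-[4-(benzyloxy)-3-methoxybenzyl]-4-[4-(benzyloxy)-3-methoxybenzoyl]dihydrofuran-2(3H)-one, via hydroxymethyl keto acid 12 (not isolated)
Conditions: 37% aq. HCHO (2 equiv), 0.5 M aq. NaOH (1.5 equiv), THF, 20 °C, 3 h; then 2 M HCl to pH 1, 40 °C, 1 h
Reagents that add atoms: none
Why: Crossed aldol (hydroxymethylation) at the only enolisable ketone α-carbon, then acid-promoted γ-lactonisation, in which the new C4 centre is α to the ketone, epimerises via the enol and settles trans to the C3 benzyl group to give (3R,4R).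

**Step 7**
Reactants: 13 (3R,4R)-3-[4-(benzyloxy)-3-methoxybenzyl]-4-[4-(benzyloxy)-3-methoxybenzoyl]dihydrofuran-2(3H)-one
Product: 14 (3R,4R)-4-(4-hydroxy-3-methoxybenzoyl)-3-(4-hydroxy-3-methoxybenzyl)dihydrofuran-2(3H)-one (7-oxomatairesinol)
Conditions: H2 (1 atm), 10% Pd/C, EtOAc/THF, 20 °C, stopped at 2 equiv H2 uptake
Reagents that add atoms: none
Why: Hydrogenolysis of the two aryl benzyl ethers, which under neutral conditions is far faster than reduction of the electron-rich aryl ketone and leaves the lactone and both stereocentres untouched.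

**Step 8**
Reactants: 14 (3R,4R)-4-(4-hydroxy-3-methoxybenzoyl)-3-(4-hydroxy-3-methoxybenzyl)dihydrofuran-2(3H)-one
Product: 15 (3R,4R)-4-[(S)-hydroxy(4-hydroxy-3-methoxyphenyl)methyl]-3-(4-hydroxy-3-methoxybenzyl)dihydrofuran-2(3H)-one
Conditions: ketoreductase (NADPH-dependent KRED, Re-face-selective hit from a panel), NADP+ (cat.), iPrOH (20% v/v), KH2PO4/K2HPO4 buffer (0.1 M, pH 7.0), DMSO (5% v/v), 30 °C
Reagents that add atoms: none
Why: Ketoreductase-catalysed asymmetric carbonyl reduction, in which the enzyme delivers the NADPH hydride to the Re face of the aryl ketone under catalyst control to set the carbinol centre as S, at neutral pH that preserves the lactone, the trans ring centres and the p-hydroxybenzylic alcohol.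

**Compound list**
1 | 4-(benzyloxy)-3-methoxybenzaldehyde | O=Cc1ccc(OCc2ccccc2)c(OC)c1 | starting material
2 | dimethyl succinate | COC(=O)CCC(=O)OC | starting material
3 | (E)-4-[4-(benzyloxy)-3-methoxyphenyl]-3-(methoxycarbonyl)but-3-enoic acid | COC(=O)/C(CC(=O)O)=C/c1ccc(OCc2ccccc2)c(OC)c1 | intermediate
4 | (R)-4-[4-(benzyloxy)-3-methoxyphenyl]-3-(methoxycarbonyl)butanoic acid | COC(=O)[C@H](Cc1ccc(OCc2ccccc2)c(OC)c1)CC(=O)O | intermediate
5 | methyl (R)-2-[4-(benzyloxy)-3-methoxybenzyl]-4-(1H-imidazol-1-yl)-4-oxobutanoate (acyl imidazolide) | COC(=O)[C@H](Cc1ccc(OCc2ccccc2)c(OC)c1)CC(=O)n1ccnc1 | intermediate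
6 | methyl (R)-2-[4-(benzyloxy)-3-methoxybenzyl]-4-[methoxy(methyl)amino]-4-oxobutanoate | COC(=O)[C@H](Cc1ccc(OCc2ccccc2)c(OC)c1)CC(=O)N(C)OC | intermediate
7 | 1-(benzyloxy)-4-bromo-2-methoxybenzene | COc1cc(Br)ccc1OCc1ccccc1 | starting material
8 | [4-(benzyloxy)-3-methoxyphenyl]magnesium bromide | COc1cc([Mg]Br)ccc1OCc1ccccc1 | intermediate
9 | methyl (R)-2-[4-(benzyloxy)-3-methoxybenzyl]-4-[4-(benzyloxy)-3-methoxyphenyl]-4-oxobutanoate | COC(=O)[C@H](Cc1ccc(OCc2ccccc2)c(OC)c1)CC(=O)c1ccc(OCc2ccccc2)c(OC)c1 | intermediate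
10 | (R)-2-[4-(benzyloxy)-3-methoxybenzyl]-4-[4-(benzyloxy)-3-methoxyphenyl]-4-oxobutanoic acid | OC(=O)[C@H](Cc1ccc(OCc2ccccc2)c(OC)c1)CC(=O)c1ccc(OCc2ccccc2)c(OC)c1 | intermediate
11 | formaldehyde | C=O | starting material
12 | (2R,3R)-2-[4-(benzyloxy)-3-methoxybenzyl]-4-[4-(benzyloxy)-3-methoxyphenyl]-3-(hydroxymethyl)-4-oxobutanoic acid (hydroxymethyl keto acid; C3 equilibrates with its epimer in the flask) | COc1cc(C[C@@H](C(=O)O)[C@H](CO)C(=O)c2ccc(OCc3ccccc3)c(OC)c2)ccc1OCc1ccccc1 | intermediate
13 | (3R,4R)-3-[4-(benzyloxy)-3-methoxybenzyl]-4-[4-(benzyloxy)-3-methoxybenzoyl]dihydrofuran-2(3H)-one | COc1cc(C[C@H]2C(=O)OC[C@@H]2C(=O)c2ccc(OCc3ccccc3)c(OC)c2)ccc1OCc1ccccc1 | intermediate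
14 | (3R,4R)-4-(4-hydroxy-3-methoxybenzoyl)-3-(4-hydroxy-3-methoxybenzyl)dihydrofuran-2(3H)-one | COc1cc(C[C@H]2C(=O)OC[C@@H]2C(=O)c2ccc(O)c(OC)c2)ccc1O | intermediate
15 | (3R,4R)-4-[(S)-hydroxy(4-hydroxy-3-methoxyphenyl)methyl]-3-(4-hydroxy-3-methoxybenzyl)dihydrofuran-2(3H)-one | COc1cc(C[C@H]2C(=O)OC[C@@H]2[C@H](O)c2ccc(O)c(OC)c2)ccc1O | target

**Total step count:** 8
**Longest linear sequence:** 8 steps (1 → 15); 7 and 11 enter at steps 4 and 6 without steps of their own.

**Steps most likely to fail**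

Step 6 (hydroxymethylation–lactonisation). The risks are double hydroxymethylation, dehydration of the aldol to the α-methylene ketone (which would also expose the benzyl-bearing centre to epimerisation) and incomplete cis→trans equilibration. The fallback sets out from 9 and comes back at 13, replacing the aqueous base aldol by a Lewis-acid aldol of a preformed enol silane. Soft enolisation of 9 (TMSOTf, Et3N, CH2Cl2, 0 °C) gives methyl (2R,3Z)-2-[4-(benzyloxy)-3-methoxybenzyl]-4-[4-(benzyloxy)-3-methoxyphenyl]-4-[(trimethylsilyl)oxy]but-3-enoate F3. Mukaiyama-type hydroxymethylation of F3 with aqueous HCHO and Yb(OTf)3 (10 mol %) in THF/H2O at 20 °C gives methyl (2R,3R)-2-[4-(benzyloxy)-3-methoxybenzyl]-4-[4-(benzyloxy)-3-methoxyphenyl]-3-(hydroxymethyl)-4-oxobutanoate F4, together with its C3 epimer. Catalytic TsOH in CH2Cl2 at 20 °C then closes the lactone with loss of methanol and equilibrates the ketone-α centre to the trans lactone 13.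

Step 8 (ketoreductase reduction). The risk is that no panel enzyme combines useful activity on this hindered, α-branched, partly ionised phenolic ketone with clean 7S selectivity. The fallback sets out from 13 and comes back at 15, moving the reduction before deprotection and using a chemical catalyst. CBS reduction of 13 ((R)-2-methyl-CBS-oxazaborolidine 20 mol %, BH3·SMe2 0.7 equiv, THF, −20 °C; sense by analogy with acetophenone, both catalyst antipodes tried to find the matched case) gives (3R,4R)-3-[4-(benzyloxy)-3-methoxybenzyl]-4-[(S)-[4-(benzyloxy)-3-methoxyphenyl](hydroxy)methyl]dihydrofuran-2(3H)-one F5. Brief hydrogenolysis of F5 (H2 1 atm, Pd/C, neutral EtOAc, 20 °C, stopped at 2 equiv uptake so that the benzylic C–OH bond is not cleaved) gives 15.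

Step 4 (Grignard addition to the Weinreb amide). The risk is competing attack of the Grignard reagent on the methyl ester. The fallback sets out from 4 and comes back at 9, replacing the Grignard addition by a palladium-catalysed acylation with an ester-inert arylzinc. Acid 4 is converted with (COCl)2 and catalytic DMF (CH2Cl2, 0 → 20 °C) into methyl (R)-2-[4-(benzyloxy)-3-methoxybenzyl]-4-chloro-4-oxobutanoate F1. Separately, Grignard reagent 8 is transmetallated with ZnCl2 in THF to [4-(benzyloxy)-3-methoxyphenyl]zinc chloride F2. Negishi acylation of F1 with F2 (Pd(PPh3)4 2 mol %, THF, 0 → 20 °C) gives 9.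

**Further compounds**
F1 | step 4 | methyl (R)-2-[4-(benzyloxy)-3-methoxybenzyl]-4-chloro-4-oxobutanoate | COC(=O)[C@H](Cc1ccc(OCc2ccccc2)c(OC)c1)CC(=O)Cl
F2 | step 4 | [4-(benzyloxy)-3-methoxyphenyl]zinc chloride | COc1cc([Zn]Cl)ccc1OCc1ccccc1
F3 | step 6 | methyl (2R,3Z)-2-[4-(benzyloxy)-3-methoxybenzyl]-4-[4-(benzyloxy)-3-methoxyphenyl]-4-[(trimethylsilyl)oxy]but-3-enoate | COC(=O)[C@H](Cc1ccc(OCc2ccccc2)c(OC)c1)/C=C(\O[Si](C)(C)C)c1ccc(OCc2ccccc2)c(OC)c1
F4 | step 6 | methyl (2R,3R)-2-[4-(benzyloxy)-3-methoxybenzyl]-4-[4-(benzyloxy)-3-methoxyphenyl]-3-(hydroxymethyl)-4-oxobutanoate | COc1cc(C[C@@H](C(=O)OC)[C@H](CO)C(=O)c2ccc(OCc3ccccc3)c(OC)c2)ccc1OCc1ccccc1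
F5 | step 8 | (3R,4R)-3-[4-(benzyloxy)-3-methoxybenzyl]-4-[(S)-[4-(benzyloxy)-3-methoxyphenyl](hydroxy)methyl]dihydrofuran-2(3H)-one | COc1cc(C[C@H]2C(=O)OC[C@@H]2[C@H](O)c2ccc(OCc3ccccc3)c(OC)c2)ccc1OCc1ccccc1
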